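Its constants are assumed, and the outcome is calculated.

I watched the ligand, not the clock.

starting material 10 mM; reagent 11.0 mM; free catalyst 2.0 mM; second catalyst 1.0 mM; added ligand 2.8 mM

- the form that holds most of the catalyst when 50% of the starting material are converted (idle complex / free catalyst / dormant form)
- its share of the catalyst then

    starting material + free catalyst → free catalyst + intermediate (k1 = 41 /M/min)
    free catalyst ⇌ dormant form (K2 = 0.59, k2 = 0.0013 /min)
    free catalyst + added ligand ⇌ idle complex (K3 = 34000 /M, k3 = 66 /M/min)
    reagent + second catalyst + intermediate → second catalyst + product (k4 = 870 /M²/min)

In this flask, free catalyst converts starting material with constant 41 /M/min, and added ligand captures free catalyst with constant 66 /M/min. Through these forward steps, starting material and added ligand each lose a log-fraction, the logarithm of charge over amount left, in proportion to one shared exposure, the time integral of free catalyst. So the exposure cancels. The ratio of capture constant to conversion constant, s = 1.61, is a selectivity factor: the log-fraction of ligand lost per log-fraction of starting material lost. Half conversion is a log-fraction of 0.693.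

For a ceiling I took capture as one-way. Ligand lost sits in idle complex, and the catalyst charge is 2.0 mM, so the share is at most 94.1%. The dormant form holds no ligand and stays out of this balance.

For a floor I let idle complex undo at 0.116 /h. The ceiling's end ratio of idle complex to ligand, 2.05, is an upper limit on that ratio. Half conversion came at 0.504 h, so the log-fraction returned is at most 0.120. That gives 88.3%, so idle complex holds most of the catalyst.

| Bound | Ligand left | Idle complex share |
|---|---|---|
| Ceiling, capture one-way | 32.8% | 94.1% |
| Floor, undoing at its upper limit | 36.9% | 88.3% |

The forecast said idle complex at 90%, within 87% to 93%, since the ligand “binds tightly and quickly”; its centre lay inside my bracket.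

The simulation gave idle complex at 90.8%, inside the bracket, with free catalyst at 8.15% and dormant form at 1.05%.

In this flask, the ligand left at 0.500 h was 35.2% of its charge. That reads as an exponent of 1.51, below s. A further run removed the undoing of idle complex, and there s applies with no correction. In that run, idle complex takes 1.88 mM of the 2.0 mM charged at half conversion, so free catalyst and dormant form share a remainder of 0.117 mM. Without the undoing, the apparent order in free catalyst at half conversion rose from 1.7 to 4.1.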